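The route opens the 3(2H)-furanone ring (O, C3, C2, C1, C10; germacrane numbering) at C1–C2 and at O–C10. The C1–C10 edge is stored in a temporary γ-lactone, ring A (C1, C10, C9, C8, O8), that carries Cl and CH3 on C10. The precursor is a bis-γ-lactone, ring A bonded to the final lactone ring B. In one operation the enolate of 3-methylbut-3-en-2-one is C-acylated by ring A and the diketonate oxygen displaces the tertiary chloride with inversion. Lactone becomes furanone, C10 is fixed, and the C8 hydroxyl is released for the angelate. C7 and C11 are relayed from one purchased centre (C6); C8 is set by catalysis. Ring-closing metathesis at C4=C5 closes the ten-membered ring.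

Key step: step 11

Remark on numbering: germacrane numbering of the target is used for all intermediates (C1 furanone C=O, C2 =CH, C3 O–C=, C4=C5, C6 lactone CH–O, C7, C8 CH–O-angelate, C9 CH2, C10 quaternary, C11 CH(CH3), C12 lactone C=O). Ring A is C1/C10/C9/C8/O8 and ring B is C6/O/C12/C11/C7.

Assumption: the (R)-SEGPHOS-modified iridium catalyst is taken to deliver the allyl unit to the Re face of aliphatic aldehydes, as in the parent carbonyl allylation; with the opposite sense the (S)-ligand would be used.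

Step 1
Reactants: 1 (S)-5-(hydroxymethyl)furan-2(5H)-one
Product: 2 (S)-5-{[(tert-butyldiphenylsilyl)oxy]methyl}furan-2(5H)-one
Conditions: t-BuPh2SiCl, imidazole, CH2Cl2, 0 °C to rt
Reagents that add atoms: tert-butyl(chloro)diphenylsilane, CC(C)(C)[Si](Cl)(c1ccccc1)c1ccccc1
Why: Standard silylation of the primary alcohol leaves the purchased C6 centre untouched and installs the bulky group that later shields one face of the butenolide.

Step 2
Reactants: 2 (S)-5-{[(tert-butyldiphenylsilyl)oxy]methyl}furan-2(5H)-one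
Product: 4 (4R,5S)-5-{[(tert-butyldiphenylsilyl)oxy]methyl}-4-ethenyloxolan-2-one, via silyl ketene acetal 3 (not isolated)
Conditions: CH2=CHMgBr, CuBr·SMe2 (10 mol %), Me3SiCl, THF, −78 °C; then aq. NH4Cl
Reagents that add atoms: vinylmagnesium bromide, C=C[Mg]Br; chlorotrimethylsilane, C[Si](C)(C)Cl (its atoms stay only in 3)
Why: In this copper-catalysed, silyl-chloride-accelerated conjugate addition the vinyl group should enter C7 anti to the C6 CH2OSi group, so C7 is set by substrate control.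

Step 3
Reactants: 4 (4R,5S)-5-{[(tert-butyldiphenylsilyl)oxy]methyl}-4-ethenyloxolan-2-one
Product: 6 (3S,4S,5S)-5-{[(tert-butyldiphenylsilyl)oxy]methyl}-4-ethenyl-3-methyloxolan-2-one (all-trans), via lithium enolate 5 (not isolated)
Conditions: LiN(i-Pr)2, THF, −78 °C; then MeI, −78 to −40 °C
Reagents that add atoms: iodomethane, CI
Why: In this lactone enolate alkylation MeI should approach anti to the neighbouring C7 vinyl group, which sets C11 as the all-trans and also thermodynamically preferred epimer.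

Step 4
Reactants: 6 (3S,4S,5S)-5-{[(tert-butyldiphenylsilyl)oxy]methyl}-4-ethenyl-3-methyloxolan-2-one
Product: 8 (2S,3S,4S)-2-{[(tert-butyldiphenylsilyl)oxy]methyl}-4-methyl-5-oxooxolane-3-carbaldehyde, via secondary ozonide 7 (not isolated)
Conditions: O3, CH2Cl2, −78 °C; then Me2S, −78 °C to rt
Reagents that add atoms: ozone, [O-][O+]=O
Why: Ozonolysis with reductive work-up cleaves the only alkene to the C8 aldehyde under neutral conditions that should not epimerise C7.

Step 5
Reactants: 9 methyl 2-(hydroxymethyl)prop-2-enoate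
Product: 10 methyl 2-{[(tert-butoxycarbonyl)oxy]methyl}prop-2-enoate
Conditions: Boc2O, DMAP (cat.), CH2Cl2, 0 °C to rt
Reagents that add atoms: di-tert-butyl dicarbonate, CC(C)(C)OC(=O)OC(=O)OC(C)(C)C
Why: DMAP-catalysed carbonate formation on the primary allylic alcohol gives the allyl donor for step 6.

Step 6
Reactants: 8 (2S,3S,4S)-2-{[(tert-butyldiphenylsilyl)oxy]methyl}-4-methyl-5-oxooxolane-3-carbaldehyde; 10 methyl 2-{[(tert-butoxycarbonyl)oxy]methyl}prop-2-enoate
Product: 12 (3S,4R,5S)-5-{[(tert-butyldiphenylsilyl)oxy]methyl}-3-methyl-4-[(2R)-4-methylidene-5-oxooxolan-2-yl]oxolan-2-one, via hydroxy ester 11 (not isolated)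
Conditions: [Ir(cod)Cl]2 (2.5 mol %), (R)-SEGPHOS (5 mol %), 4-chloro-3-nitrobenzoic acid (10 mol %), Cs2CO3 (20 mol %), i-PrOH (2 equiv), THF, 70 °C
Reagents that add atoms: none
Why: Iridium-catalysed transfer-hydrogenative 2-(alkoxycarbonyl)allylation of the aldehyde followed by spontaneous lactonisation builds ring A, and C8 is set as (R) by catalyst-controlled Re-face delivery rather than by the weak bias of the substrate.

Step 7
Reactants: 12 (3S,4R,5S)-5-{[(tert-butyldiphenylsilyl)oxy]methyl}-3-methyl-4-[(2R)-4-methylidene-5-oxooxolan-2-yl]oxolan-2-one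
Product: 14 (3S,4R,5S)-5-{[(tert-butyldiphenylsilyl)oxy]methyl}-4-[(2R,4S)-4-chloro-4-methyl-5-oxooxolan-2-yl]-3-methyloxolan-2-one, via ring A lithium enolate 13 (not isolated)
Conditions: LiBH(s-Bu)3 (1.05 equiv), THF, −78 °C; then N-chlorosuccinimide, −78 to −20 °C
Reagents that add atoms: N-chlorosuccinimide, O=C1CCC(=O)N1Cl
Why: Conjugate hydride addition to the exocyclic acrylate forms the ring A enolate regiospecifically (ring B is never enolised), and electrophilic chlorination should occur anti to the bulky C8 substituent, which sets C10 as the (S)-chloride.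

Step 8
Reactants: 14 (3S,4R,5S)-5-{[(tert-butyldiphenylsilyl)oxy]methyl}-4-[(2R,4S)-4-chloro-4-methyl-5-oxooxolan-2-yl]-3-methyloxolan-2-one
Product: 15 (3S,4R,5S)-4-[(2R,4S)-4-chloro-4-methyl-5-oxooxolan-2-yl]-5-(hydroxymethyl)-3-methyloxolan-2-one
Conditions: HF·pyridine, THF, 0 °C to rt
Reagents that add atoms: none
Why: Fluoride-mediated silyl ether cleavage under non-basic conditions should leave both lactones and the tertiary chloride untouched.

Step 9
Reactants: 15 (3S,4R,5S)-4-[(2R,4S)-4-chloro-4-methyl-5-oxooxolan-2-yl]-5-(hydroxymethyl)-3-methyloxolan-2-one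
Product: 16 (2S,3R,4S)-3-[(2R,4S)-4-chloro-4-methyl-5-oxooxolan-2-yl]-4-methyl-5-oxooxolane-2-carbaldehyde
Conditions: Dess–Martin periodinane, CH2Cl2, 0 °C to rt
Reagents that add atoms: none
Why: Dess–Martin oxidation of the primary alcohol under neutral conditions should give the α-acyloxy aldehyde without epimerisation at C6.

Step 10
Reactants: 16 (2S,3R,4S)-3-[(2R,4S)-4-chloro-4-methyl-5-oxooxolan-2-yl]-4-methyl-5-oxooxolane-2-carbaldehyde
Product: 17 (3S,4R,5R)-4-[(2R,4S)-4-chloro-4-methyl-5-oxooxolan-2-yl]-5-ethenyl-3-methyloxolan-2-one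
Conditions: MePPh3Br, KN(SiMe3)2, THF, −78 to 0 °C
Reagents that add atoms: methyltriphenylphosphonium bromide, C[P+](c1ccccc1)(c1ccccc1)c1ccccc1.[Br-]
Why: Wittig methylenation with the cold, non-stabilised ylide should be faster than enolisation of the aldehyde, so the C6 vinyl group needed for ring closure is installed with C6 intact.

Step 11
Reactants: 17 (3S,4R,5R)-4-[(2R,4S)-4-chloro-4-methyl-5-oxooxolan-2-yl]-5-ethenyl-3-methyloxolan-2-one; 18 3-methylbut-3-en-2-one
Product: 21 (2R)-2-{(2R)-2-[(2R,3R,4S)-2-ethenyl-4-methyl-5-oxooxolan-3-yl]-2-hydroxyethyl}-2-methyl-5-(prop-1-en-2-yl)furan-3(2H)-one, via lithium enolate 19 (not isolated), via chloro diketone 20 (not isolated)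
Conditions: 18, LiN(i-Pr)2 (1.05 equiv each), THF, −78 °C; add 17, −78 to 0 °C; then DMPU, rt to 40 °C
Reagents that add atoms: none
Why: Proposed new method: the kinetic enolate 19 adds through C2 to the ring A carbonyl C1, the tetrahedral intermediate opens to the C8 alkoxide, proton transfer gives the diketonate of 20, and its oxygen on C3 displaces chloride at C10, so C1–C2 and O–C10 form in one flask and one equivalent of base ends as LiCl. The closest known reaction types are the Claisen-type acylation of ketone enolates by lactones, the cyclisation of 4-halo-1,3-diketones (made from α-haloacyl halides) to 3(2H)-furanones, and SN2 displacement at tertiary α-chloro carbonyl compounds with inversion; their merger on an α-chloro lactone is new. The only ring closed is the furanone, by a 5-exo-tet attack with the C–Cl bond anti to the incoming oxygen. The only new stereocentre, C10, is controlled by stereospecific inversion of the (S)-chloride, itself relayed from C8, so it should emerge as (R). Chemoselectivity for ring A over ring B is needed and should be secured by the inductive activation of C1 by chlorine and by the fact that ring A cannot be enolised, while closure through oxygen rather than carbon follows from the strain of the alternative cyclopropanone. Close to one equivalent of enolate keeps O8 protonated, which should suppress Grob-type fragmentation, relactonisation and loss of HCl, and a shift of ring B to O8 is disfavoured because it would give an all-cis lactone.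

Step 12
Reactants: 21 (2R)-2-{(2R)-2-[(2R,3R,4S)-2-ethenyl-4-methyl-5-oxooxolan-3-yl]-2-hydroxyethyl}-2-methyl-5-(prop-1-en-2-yl)furan-3(2H)-one; 22 angelic acid, (Z)-2-methylbut-2-enoic acid
Product: 24 (1R)-1-[(2R,3R,4S)-2-ethenyl-4-methyl-5-oxooxolan-3-yl]-2-[(2R)-2-methyl-3-oxo-5-(prop-1-en-2-yl)-2,3-dihydrofuran-2-yl]ethyl (Z)-2-methylbut-2-enoate, via mixed anhydride 23 (not isolated)
Conditions: 22, 2,4,6-trichlorobenzoyl chloride, Et3N, toluene, rt; then 21, 80 °C
Reagents that add atoms: 2,4,6-trichlorobenzoyl chloride, O=C(Cl)c1c(Cl)cc(Cl)cc1Cl (its atoms stay only in 23)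
Why: Yamaguchi-type esterification through mixed anhydride 23 without a nucleophilic catalyst is the established way to acylate hindered secondary alcohols with angelic acid while avoiding Z to E isomerisation to the tiglate.

Step 13
Reactants: 24 (1R)-1-[(2R,3R,4S)-2-ethenyl-4-methyl-5-oxooxolan-3-yl]-2-[(2R)-2-methyl-3-oxo-5-(prop-1-en-2-yl)-2,3-dihydrofuran-2-yl]ethyl (Z)-2-methylbut-2-enoate
Product: 25 CNP0278264.1, (6R,7R,8R,10R,11S)-8-angeloyloxy-1-oxo-3,10-epoxygermacra-2,4Z-dien-6,12-olide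
Conditions: second-generation Hoveyda–Grubbs catalyst RuCl2(H2IMes)(=CH-C6H4-2-O-i-Pr) (20 mol %), 1,4-benzoquinone (20 mol %), toluene (1 mM), 110 °C
Reagents that add atoms: none
Why: In this ring-closing metathesis the catalyst should load on the C6 vinyl group and close onto the isopropenyl group, the oxygen-bridged ten-membered ring can hold C4=C5 only with C3 and C6 cis (Z), and the trisubstituted electron-poor angelate alkene should stay inert.

Compound list
1 | (S)-5-(hydroxymethyl)furan-2(5H)-one | OC[C@H]1OC(=O)C=C1 | starting material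
2 | (S)-5-{[(tert-butyldiphenylsilyl)oxy]methyl}furan-2(5H)-one | CC(C)(C)[Si](c1ccccc1)(c2ccccc2)OC[C@H]3OC(=O)C=C3 | intermediate
3 | trimethylsilyl ketene acetal of lactone 4 (C6 and C7 as in 4) | CC(C)(C)[Si](c1ccccc1)(c2ccccc2)OC[C@H]3OC(O[Si](C)(C)C)=C[C@@H]3C=C | intermediate
4 | (4R,5S)-5-{[(tert-butyldiphenylsilyl)oxy]methyl}-4-ethenyloxolan-2-one (trans) | CC(C)(C)[Si](c1ccccc1)(c2ccccc2)OC[C@H]3OC(=O)C[C@@H]3C=C | intermediate
5 | lithium enolate of lactone 4 | [Li+].CC(C)(C)[Si](c1ccccc1)(c2ccccc2)OC[C@H]3OC([O-])=C[C@@H]3C=C | intermediate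
6 | (3S,4S,5S)-5-{[(tert-butyldiphenylsilyl)oxy]methyl}-4-ethenyl-3-methyloxolan-2-one (all-trans) | CC(C)(C)[Si](c1ccccc1)(c2ccccc2)OC[C@H]3OC(=O)[C@@H](C)[C@@H]3C=C | intermediate
7 | secondary ozonide (1,2,4-trioxolane) of 6 | CC(C)(C)[Si](c1ccccc1)(c2ccccc2)OC[C@H]3OC(=O)[C@@H](C)[C@@H]3C4OOCO4 | intermediate
8 | (2S,3S,4S)-2-{[(tert-butyldiphenylsilyl)oxy]methyl}-4-methyl-5-oxooxolane-3-carbaldehyde | CC(C)(C)[Si](c1ccccc1)(c2ccccc2)OC[C@H]3OC(=O)[C@@H](C)[C@@H]3C=O | intermediate
9 | methyl 2-(hydroxymethyl)prop-2-enoate | C=C(CO)C(=O)OC | starting material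
10 | methyl 2-{[(tert-butoxycarbonyl)oxy]methyl}prop-2-enoate | C=C(COC(=O)OC(C)(C)C)C(=O)OC | intermediate
11 | methyl 2-{(2R)-2-hydroxy-2-[ring B of 8]ethyl}prop-2-enoate (open form of 12) | CC(C)(C)[Si](c1ccccc1)(c2ccccc2)OC[C@H]3OC(=O)[C@@H](C)[C@@H]3[C@H](O)CC(=C)C(=O)OC | intermediate
12 | (3S,4R,5S)-5-{[(tert-butyldiphenylsilyl)oxy]methyl}-3-methyl-4-[(2R)-4-methylidene-5-oxooxolan-2-yl]oxolan-2-one | CC(C)(C)[Si](c1ccccc1)(c2ccccc2)OC[C@H]3OC(=O)[C@@H](C)[C@@H]3[C@H]4CC(=C)C(=O)O4 | intermediate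
13 | ring A lithium enolate formed from 12 by conjugate hydride addition | [Li+].CC(C)(C)[Si](c1ccccc1)(c2ccccc2)OC[C@H]3OC(=O)[C@@H](C)[C@@H]3[C@H]4CC(C)=C([O-])O4 | intermediate
14 | (3S,4R,5S)-5-{[(tert-butyldiphenylsilyl)oxy]methyl}-4-[(2R,4S)-4-chloro-4-methyl-5-oxooxolan-2-yl]-3-methyloxolan-2-one | CC(C)(C)[Si](c1ccccc1)(c2ccccc2)OC[C@H]3OC(=O)[C@@H](C)[C@@H]3[C@H]4C[C@](C)(Cl)C(=O)O4 | intermediate
15 | (3S,4R,5S)-4-[(2R,4S)-4-chloro-4-methyl-5-oxooxolan-2-yl]-5-(hydroxymethyl)-3-methyloxolan-2-one | OC[C@H]1OC(=O)[C@@H](C)[C@@H]1[C@H]2C[C@](C)(Cl)C(=O)O2 | intermediate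
16 | (2S,3R,4S)-3-[(2R,4S)-4-chloro-4-methyl-5-oxooxolan-2-yl]-4-methyl-5-oxooxolane-2-carbaldehyde | O=C[C@H]1OC(=O)[C@@H](C)[C@@H]1[C@H]2C[C@](C)(Cl)C(=O)O2 | intermediate
17 | (3S,4R,5R)-4-[(2R,4S)-4-chloro-4-methyl-5-oxooxolan-2-yl]-5-ethenyl-3-methyloxolan-2-one | C=C[C@H]1OC(=O)[C@@H](C)[C@@H]1[C@H]2C[C@](C)(Cl)C(=O)O2 | intermediate
18 | 3-methylbut-3-en-2-one | CC(=O)C(C)=C | starting material
19 | lithium 3-methylbuta-1,3-dien-2-olate | [Li+].[O-]C(=C)C(C)=C | intermediate
20 | (6S,8R)-6-chloro-8-[(2R,3R,4S)-2-ethenyl-4-methyl-5-oxooxolan-3-yl]-8-hydroxy-2,6-dimethyloct-1-ene-3,5-dione | C=C(C)C(=O)CC(=O)[C@@](C)(Cl)C[C@@H](O)[C@@H]1[C@@H](C=C)OC(=O)[C@H]1C | intermediate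
21 | (2R)-2-{(2R)-2-[(2R,3R,4S)-2-ethenyl-4-methyl-5-oxooxolan-3-yl]-2-hydroxyethyl}-2-methyl-5-(prop-1-en-2-yl)furan-3(2H)-one | C=C(C)C1=CC(=O)[C@](C)(O1)C[C@@H](O)[C@@H]2[C@@H](C=C)OC(=O)[C@H]2C | intermediate
22 | angelic acid, (Z)-2-methylbut-2-enoic acid | C/C=C(/C)C(=O)O | starting material
23 | angelic 2,4,6-trichlorobenzoic anhydride | C/C=C(/C)C(=O)OC(=O)c1c(Cl)cc(Cl)cc1Cl | intermediate
24 | (1R)-1-[(2R,3R,4S)-2-ethenyl-4-methyl-5-oxooxolan-3-yl]-2-[(2R)-2-methyl-3-oxo-5-(prop-1-en-2-yl)-2,3-dihydrofuran-2-yl]ethyl (Z)-2-methylbut-2-enoate | C/C=C(/C)C(=O)O[C@H](C[C@@]1(C)OC(=CC1=O)C(C)=C)[C@@H]2[C@@H](C=C)OC(=O)[C@H]2C | intermediate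
25 | CNP0278264.1, (6R,7R,8R,10R,11S)-8-angeloyloxy-1-oxo-3,10-epoxygermacra-2,4Z-dien-6,12-olide | C/C=C(/C)C(=O)O[C@@H]1C[C@@]2(C)OC(=CC2=O)/C(C)=C\[C@H]2OC(=O)[C@@H](C)[C@@H]21 | target

Total step count: 13. Longest linear sequence: 12 (steps 1–4 and 6–13).

Steps most likely to fail

1. Step 11 (Proposed new method). The enolate may attack the ring B carbonyl in competition. HCl may be lost by elimination before the oxygen closes. The tertiary chloride may ionise, with erosion of the stereochemical information at C10.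
The fallback uses known chemistry: an open-chain acyl donor, with the two bonds made in separate flasks. It sets out from 17.
   - Aminolysis of the activated ring A with MeNH(OMe)·HCl and AlMe3 (CH2Cl2, 0 °C) should give the hydroxy Weinreb amide F1.
   - TESOTf and 2,6-lutidine give its triethylsilyl ether F2, which can no longer relactonise.
   - Acylation of enolate 19 by this amide (THF, −78 to 0 °C) gives the isolable chloro diketone silyl ether F3.
   - K2CO3 in DMF closes the ring by the known cyclisation of 4-halo-1,3-diketones to the furanone silyl ether F4.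
   - HF·pyridine then comes back to the route at 21.

2. Step 13. Ring closure onto the hindered 1,1-disubstituted alkene may be slower than intermolecular metathesis at the vinyl group, so that oligomerisation takes over, or the catalyst may decompose at the temperature needed.
The fallback replaces metathesis by an olefination. It sets out from 14 and comes back at 25.
   - The dianion of diethyl (3-oxobutan-2-yl)phosphonate (NaH, then n-BuLi, THF) takes the place of 19 in the annulation and should give the phosphonate furanone alcohol F5 (both epimers at C4).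
   - Angeloylation as in step 12 gives the phosphonate angelate F6.
   - HF·pyridine gives the primary alcohol F7, and Dess–Martin periodinane gives the aldehyde F8.
   - An intramolecular Horner–Wadsworth–Emmons reaction (LiCl, DBU, MeCN, high dilution) then forms C4=C5 and gives 25.

3. Step 6. Under warm, weakly basic conditions the aldehyde may epimerise at C7 or open ring B by β-elimination, and catalyst control at C8 may be eroded by the branched substrate.
The fallback is a reagent-controlled addition at low temperature followed by a carbonylation. It sets out from 8.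
   - The allenylboronate of diisopropyl tartrate (the antipode that attacks the Re face; toluene, −78 °C) should give the homopropargylic alcohol F9.
   - Cyclocarbonylation (PdCl2, thiourea, CO at 1 atm, acetone, 50 °C) closes the α-methylene lactone and comes back to the route at 12.

Further compounds
F1 | step 11 | (2S,4R)-2-chloro-4-[(2R,3R,4S)-2-ethenyl-4-methyl-5-oxooxolan-3-yl]-4-hydroxy-N-methoxy-N,2-dimethylbutanamide | CON(C)C(=O)[C@@](C)(Cl)C[C@@H](O)[C@@H]1[C@@H](C=C)OC(=O)[C@H]1C
F2 | step 11 | triethylsilyl ether of F1 | CON(C)C(=O)[C@@](C)(Cl)C[C@@H](O[Si](CC)(CC)CC)[C@@H]1[C@@H](C=C)OC(=O)[C@H]1C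
F3 | step 11 | triethylsilyl ether of chloro diketone 20 | C=C(C)C(=O)CC(=O)[C@@](C)(Cl)C[C@@H](O[Si](CC)(CC)CC)[C@@H]1[C@@H](C=C)OC(=O)[C@H]1C
F4 | step 11 | triethylsilyl ether of furanone alcohol 21 | C=C(C)C1=CC(=O)[C@](C)(O1)C[C@@H](O[Si](CC)(CC)CC)[C@@H]2[C@@H](C=C)OC(=O)[C@H]2C
F5 | step 13 | diethyl {1-[(5R)-5-{(2R)-2-hydroxy-2-[ring B with CH2OSi(t-Bu)Ph2 at C6]ethyl}-5-methyl-4-oxo-4,5-dihydrofuran-2-yl]ethyl}phosphonate (C4 epimers) | CCOP(=O)(OCC)C(C)C1=CC(=O)[C@](C)(O1)C[C@@H](O)[C@@H]2[C@@H](CO[Si](c3ccccc3)(c4ccccc4)C(C)(C)C)OC(=O)[C@H]2C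
F6 | step 13 | C8 angelate of F5 | C/C=C(/C)C(=O)O[C@H](C[C@@]1(C)OC(=CC1=O)C(C)P(=O)(OCC)OCC)[C@@H]2[C@@H](CO[Si](c3ccccc3)(c4ccccc4)C(C)(C)C)OC(=O)[C@H]2C
F7 | step 13 | primary alcohol from desilylation of F6 | C/C=C(/C)C(=O)O[C@H](C[C@@]1(C)OC(=CC1=O)C(C)P(=O)(OCC)OCC)[C@@H]2[C@@H](CO)OC(=O)[C@H]2C
F8 | step 13 | C5 aldehyde from oxidation of F7 | C/C=C(/C)C(=O)O[C@H](C[C@@]1(C)OC(=CC1=O)C(C)P(=O)(OCC)OCC)[C@@H]2[C@@H](C=O)OC(=O)[C@H]2C
F9 | step 6 | (3S,4R,5S)-5-{[(tert-butyldiphenylsilyl)oxy]methyl}-4-[(1R)-1-hydroxybut-3-yn-1-yl]-3-methyloxolan-2-one | CC(C)(C)[Si](c1ccccc1)(c2ccccc2)OC[C@H]3OC(=O)[C@@H](C)[C@@H]3[C@H](O)CC#C
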